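Count first how much G is charged per L charged: the average chain length is the G gone into chains divided by the chains begun.

| setting | cedar | elm | noon | dawn |
|---|---|---|---|---|
| G | 1.7 mM | 3.4 mM | 2.0 mM | 4.0 mM |
| L | 36 µM | 36 µM | 36 µM | 36 µM |
| remark | run made earlier | run made earlier |  |  |
| time |  |  | 6.0 min | 6.0 min |

| run | time / min | E / % | G / % |
|---|---|---|---|
| cedar | 0.333 | 26.9 | 74.3 |
| cedar | 1.00 | 45.4 | 54.1 |
| cedar | 1.50 | 52.7 | 48.2 |
| cedar | 2.50 | 60.3 | 39.4 |
| cedar | 4.00 | 67.3 | 33.7 |
| cedar | 5.00 | 67.9 | 31.2 |
| cedar | 6.00 | 70.3 | 26.8 |
| elm | 0.500 | 33.0 | 66.3 |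
| elm | 0.667 | 38.7 | 61.9 |
| elm | 1.00 | 46.7 | 53.1 |
| elm | 1.50 | 53.5 | 48.2 |
| elm | 2.50 | 58.4 | 40.5 |
| elm | 4.00 | 63.9 | 34.7 |
| elm | 6.00 | 71.5 | 29.0 |

(standard deviation of a reading: 1 percentage point)

- in percentages every species weighs as the G in it: one X counts as two
- the average divides the monomer in chains by the number of chains begun, living and dead together
- steps under discussion: G + L -> Q + E; G + Q -> E + Q; 2 G -> X; 2 Q -> D; L -> J
- the earlier runs do not show the number of chains; that part of a forecast is a guess

1. which of the two ends with the longer chains by the average number of monomer units in a chain (chains begun, living or dead) ("neither" if they lie within 10%) (noon / dawn / neither)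
2. average number of monomer units in a chain (chains begun, living or dead) at the end, noon
3. average number of monomer units in a chain (chains begun, living or dead) at the end, dawn

We need two things: the fraction of the charged G that stands as E at the end, and the chains begun per L. The first can be read. Cedar and elm, with twice the G at the same L, give E fractions of 52.7% and 53.5% at 1.50 min, then 70.3% and 71.5% at 6.00 min. These pairs differ by about the scatter of a reading. That is how a loss of G of first order in G looks, with the fraction converted by a given time at a fixed L not depending on the G charge. Noon and dawn have the L of those runs and end at that time, so we carry over 70.9%, the end fraction, the mean of the two last E readings.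

The second is a guess, since the readings show no chains: we take one chain per L. Our reckoning is then the end fraction times the G charged per L charged, which gives 39.4 for noon and 78.8 for dawn.

The forecast used elm's reading instead of our mean. It says 40 for noon and 79 for dawn, with dawn the longer, and holds that “initiation looks fast and nearly complete”.

The flask gives 40.6 for noon and 79.6 for dawn, so dawn has the longer chains. E ends at 71.0% in noon and 70.6% in dawn.

    G + L → Q + E (k = 350 M⁻¹ s⁻¹)
    G + Q → E + Q, rate k2*[Q]*[G] (k = 650 M⁻¹ s⁻¹)
    2 G → X (k = 0.00850 M⁻¹ s⁻¹)
    2 Q → D (k = 830 M⁻¹ s⁻¹)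
    L → J (k = 0.0200 s⁻¹)

Dawn's chains are about twice as long as noon's. The simulated run of dawn with noon's G gives 40.6 against 79.6, so the difference in concentration of G is the main reason for that gap. Our 70.9% was read at one L charge, and dawn's neighbour has 0.061 mM of L. There the carried fraction gives 46.5. The computed length is 50.7, with E at 76.2%, more than the carried 70.9%.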